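**Plan**

Locants used for every intermediate: C1 (bears C7H2OBz)=C2H–C3H(OMe)–C4H(OH)–C5H(OBz)–C6H(OH)–back to C1.
Retrosynthesis: (a) remove both benzoates; (b) turn the C5/C6 cis-diol back into C5=C6; (c) re-close the C4 oxygen onto C1 with loss of MeOH from C3, so that C1=C2–C3 becomes C1–C2=C3; (d) cut C1–C2 and C3–C4 together.
Enabling feature: O4 stands 1,4 across the carbocycle from sp2 C1, and C1=C2–C3(OMe) is the scar of a conjugate addition/β-elimination. Once bridged, the ring is a 7-oxabicyclo[2.2.1]hepta-2,5-diene. Its C1–C6–C5–C4–O unit (with C7) is the ring of furfuryl alcohol and its C2–C3 unit is an alkyne.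
Forward: silylated furfuryl alcohol and ethynyl p-tolyl sulfone undergo a Diels–Alder reaction that closes the carbocycle. Methoxide then opens the strained bridge, which sets C3 and makes C1=C2. Lipase resolution, osmylation (C5, C6), removal of the sulfone and silyl helpers, and two regioselective benzoylations follow.
Stereochemistry: the bridge oxygen marks one face. MeO⁻ adds exo, so C3 is cis to O4, and OsO4 adds anti to O4 and OMe, which sets C5 and C6. The absolute configuration comes from a biocatalytic kinetic resolution of the C4 carbinol, so one centre is chosen and three are relayed.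

Key step: step 2

Remark: 4, 5, 6 and F1 are racemates. Their SMILES give both enantiomers joined by a dot, with the one that leads to the target first. Starred descriptors are relative.

Step 1
Reactants: 1 furfuryl alcohol
Product: 2 tert-butyl(furan-2-ylmethoxy)dimethylsilane
Conditions: TBSCl, imidazole, CH2Cl2, 0 °C to rt
Reagents that add atoms: tert-butyldimethylsilyl chloride, CC(C)(C)[Si](C)(C)Cl
Why: Standard imidazole-promoted O-silylation of a primary alcohol; the silyl ether keeps O7 from being deprotonated in step 3 and acylated in step 4, and it tolerates heat, alkoxide, OsO4 and Na(Hg).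

Step 2
Reactants: 2 tert-butyl(furan-2-ylmethoxy)dimethylsilane; 3 ethynyl p-tolyl sulfone
Product: 4 rac-(1S*,4S*)-1-[(tert-butyldimethylsilyloxy)methyl]-2-(p-tolylsulfonyl)-7-oxabicyclo[2.2.1]hepta-2,5-diene
Conditions: near-equimolar 2 and 3, BHT (cat.), toluene, 80 °C, sealed tube
Reagents that add atoms: none
Why: Concerted suprafacial [4π+2π] cycloaddition: the furan diene C1=C6–C5=C4 adds across the sulfonyl-activated triple bond C2≡C3, so that C1–C2 and C3–C4 form in one transition state. The closest known reaction type is the Diels–Alder reaction of ethynyl aryl sulfones (acetylene equivalents) with furans and N-acylpyrroles. The six-membered carbocycle is closed by intermolecular cycloaddition, and the furan oxygen becomes the one-atom bridge, so the two five-membered oxa rings of the bicycle arise from the same two bonds. The new stereocentres are the bridgeheads C1 and C4: their relative configuration is dictated by the bridge geometry, an alkyne raises no endo/exo question, and the adduct is racemic (C4 is selected in step 4, C1 becomes sp2 in step 3). The step needs "ortho" regioselectivity, which the substrate secures electronically: the larger HOMO coefficient of a 2-alkylfuran lies at the free α-carbon (C4) and pairs with the larger LUMO coefficient at the unsubstituted alkyne carbon (C3), which puts the sulfonyl carbon next to the substituted bridgehead. Moderate temperature and near-equimolar amounts should hold back a second cycloaddition onto the hindered vinyl sulfone, and the alkyne oxidation level stores the strain and the acceptor that step 3 uses.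

Step 3
Reactants: 4 rac-oxanorbornadienyl sulfone
Product: 6 rac-(3S*,4S*)-1-[(tert-butyldimethylsilyloxy)methyl]-3-methoxy-2-(p-tolylsulfonyl)cyclohexa-1,5-dien-4-ol (OMe cis to OH), via potassium sulfonyl carbanion 5 (not isolated)
Conditions: KOMe (1.1 equiv), 18-crown-6 (10 mol %), THF, −40 to 0 °C; AcOH (1.1 equiv) at −40 °C
Reagents that add atoms: potassium methoxide, C[O-].[K+]
Why: Oxa-Michael addition/E1cB cascade of the kind known for 7-oxanorbornenyl vinyl sulfones: methoxide attacks the β-carbon C3 from the exo face (syn to the bridge oxygen, the endo face being shielded by C5=C6), so OMe ends cis to O4, and carbanion 5, whose lone pair develops endo and nearly antiperiplanar to C1–O, expels the bridge oxygen with release of ring strain, which turns the C1–C2 bond of step 2 into C1=C2 while the sulfone holds the cyclohexadienol back from aromatising.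

Step 4
Reactants: 6 rac-dienol
Product: 7 (3S,4S)-1-[(tert-butyldimethylsilyloxy)methyl]-3-methoxy-2-(p-tolylsulfonyl)cyclohexa-1,5-dien-4-ol
Conditions: Burkholderia cepacia lipase (Amano lipase PS, immobilised), vinyl acetate, MTBE, 30 °C, stopped just past half conversion; chromatography
Reagents that add atoms: none
Why: Lipase-catalysed kinetic resolution by irreversible transesterification: by the empirical size rule for secondary alcohols the (4R) carbinol (large group = the C3 side with OMe and the sulfonylvinyl unit, medium group = the flat C5=C6 vinyl) should be acetylated faster, so the (3S,4S)-alcohol should remain unreacted and fix the absolute configuration of the whole series.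

Step 5
Reactants: 7 (3S,4S)-dienol
Product: 8 (3S,4S,5R,6R)-1-[(tert-butyldimethylsilyloxy)methyl]-3-methoxy-2-(p-tolylsulfonyl)cyclohex-1-ene-4,5,6-triol
Conditions: OsO4 (2 mol %), NMO (1.5 equiv), acetone–H2O, 0 °C to rt
Reagents that add atoms: N-methylmorpholine N-oxide, C[N+]1([O-])CCOCC1; water, O
Why: Upjohn dihydroxylation: C1=C2 is switched off by the sulfonyl group and by full substitution, so OsO4 should take the electron-richer C5=C6 and approach anti to the allylic O4 and the homoallylic OMe (both on one face), which sets C5–OH and C6–OH cis to each other and trans to O4.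

Step 6
Reactants: 8 sulfonyl triol
Product: 9 (3R,4S,5R,6R)-1-[(tert-butyldimethylsilyloxy)methyl]-3-methoxycyclohex-1-ene-4,5,6-triol
Conditions: 6 % Na(Hg), Na2HPO4, MeOH–THF, −20 to 0 °C
Reagents that add atoms: none
Why: Reductive desulfonylation of a vinyl sulfone by electron transfer (C–S cleavage, then protonation of the vinyl anion in place): the six-membered ring forbids allene formation, so OMe stays, the free hydroxyls and the silyl ether are poor leaving groups, the buffer prevents base-induced isomerisation of the γ-hydroxy vinyl sulfone, and no stereocentre is touched.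

Step 7
Reactants: 9 silyl ether triol
Product: 10 (3R,4S,5R,6R)-1-(hydroxymethyl)-3-methoxycyclohex-1-ene-4,5,6-triol
Conditions: camphor-10-sulfonic acid (10 mol %), MeOH, 0 °C to rt
Reagents that add atoms: none
Why: Acid-catalysed methanolysis of a primary TBS ether, mild enough to leave the allylic methyl ether and the allylic alcohol un-ionised.

Step 8
Reactants: 10 tetrol
Product: 11 [(3R,4S,5R,6R)-4,5,6-trihydroxy-3-methoxycyclohex-1-en-1-yl]methyl benzoate
Conditions: BzCl (1.05 equiv), pyridine, −40 °C
Reagents that add atoms: benzoyl chloride, O=C(Cl)c1ccccc1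
Why: Rate-controlled acylation: the primary allylic O7–H should react much faster than the three secondary hydroxyls at low temperature, as in the 6-O-benzoylation of unprotected hexopyranosides.

Step 9
Reactants: 11 primary benzoate triol
Product: 12 [(3R,4R,5R,6R)-5-(benzoyloxy)-4,6-dihydroxy-3-methoxycyclohex-1-en-1-yl]methyl benzoate (target)
Conditions: BzCl (1.1 equiv), Me2SnCl2 (5 mol %), iPr2NEt (2 equiv), THF, rt
Reagents that add atoms: benzoyl chloride, O=C(Cl)c1ccccc1
Why: Organotin-catalysed regioselective acylation of a cis-1,2-diol: in the half-chair C4–OH and C5–OH are equatorial and C6–OH is pseudoaxial, the tin centre binds the C5/C6 cis-diol as a five-membered stannylene and activates the equatorial O5, the same pattern as the 3-O-benzoylation of 6-O-protected mannopyranosides, and no stereocentre is touched.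

**Compound list**

1 | furfuryl alcohol | OCc1ccco1 | starting material
2 | tert-butyl(furan-2-ylmethoxy)dimethylsilane | CC(C)(C)[Si](C)(C)OCc1ccco1 | intermediate
3 | ethynyl p-tolyl sulfone | C#CS(=O)(=O)c1ccc(C)cc1 | starting material
4 | rac-(1S*,4S*)-1-[(tert-butyldimethylsilyloxy)methyl]-2-(p-tolylsulfonyl)-7-oxabicyclo[2.2.1]hepta-2,5-diene | [C@@]12(CO[Si](C)(C)C(C)(C)C)O[C@@H](C=C1)C=C2S(=O)(=O)c1ccc(C)cc1.[C@]12(CO[Si](C)(C)C(C)(C)C)O[C@H](C=C1)C=C2S(=O)(=O)c1ccc(C)cc1 | intermediate
5 | potassium salt of the C2 carbanion of rac-3-exo-methoxy-2-(p-tolylsulfonyl)-1-[(tert-butyldimethylsilyloxy)methyl]-7-oxabicyclo[2.2.1]hept-5-ene | CO[C@@H]1[C-](S(=O)(=O)c2ccc(C)cc2)[C@@]2(CO[Si](C)(C)C(C)(C)C)C=C[C@@H]1O2.[K+].CO[C@H]1[C-](S(=O)(=O)c2ccc(C)cc2)[C@]2(CO[Si](C)(C)C(C)(C)C)C=C[C@H]1O2.[K+] | intermediate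
6 | rac-(3S*,4S*)-1-[(tert-butyldimethylsilyloxy)methyl]-3-methoxy-2-(p-tolylsulfonyl)cyclohexa-1,5-dien-4-ol | CO[C@@H]1C(S(=O)(=O)c2ccc(C)cc2)=C(CO[Si](C)(C)C(C)(C)C)C=C[C@@H]1O.CO[C@H]1C(S(=O)(=O)c2ccc(C)cc2)=C(CO[Si](C)(C)C(C)(C)C)C=C[C@H]1O | intermediate
7 | (3S,4S)-1-[(tert-butyldimethylsilyloxy)methyl]-3-methoxy-2-(p-tolylsulfonyl)cyclohexa-1,5-dien-4-ol | CO[C@@H]1C(S(=O)(=O)c2ccc(C)cc2)=C(CO[Si](C)(C)C(C)(C)C)C=C[C@@H]1O | intermediate
8 | (3S,4S,5R,6R)-1-[(tert-butyldimethylsilyloxy)methyl]-3-methoxy-2-(p-tolylsulfonyl)cyclohex-1-ene-4,5,6-triol | CO[C@@H]1C(S(=O)(=O)c2ccc(C)cc2)=C(CO[Si](C)(C)C(C)(C)C)[C@@H](O)[C@@H](O)[C@@H]1O | intermediate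
9 | (3R,4S,5R,6R)-1-[(tert-butyldimethylsilyloxy)methyl]-3-methoxycyclohex-1-ene-4,5,6-triol | CO[C@@H]1C=C(CO[Si](C)(C)C(C)(C)C)[C@@H](O)[C@@H](O)[C@@H]1O | intermediate
10 | (3R,4S,5R,6R)-1-(hydroxymethyl)-3-methoxycyclohex-1-ene-4,5,6-triol | CO[C@@H]1C=C(CO)[C@@H](O)[C@@H](O)[C@@H]1O | intermediate
11 | [(3R,4S,5R,6R)-4,5,6-trihydroxy-3-methoxycyclohex-1-en-1-yl]methyl benzoate | CO[C@@H]1C=C(COC(=O)c2ccccc2)[C@@H](O)[C@@H](O)[C@@H]1O | intermediate
12 | [(3R,4R,5R,6R)-5-(benzoyloxy)-4,6-dihydroxy-3-methoxycyclohex-1-en-1-yl]methyl benzoate | CO[C@@H]1C=C(COC(=O)c2ccccc2)[C@@H](O)[C@@H](O[C](=O)c2ccccc2)[C@@H]1O | target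

Total step count: 9. Longest linear sequence: 9 steps (1 to 12).

**Steps most likely to fail**

Step 4. The enzyme may discriminate poorly between the enantiomers, or may acylate a carbinol flanked by OMe only slowly. The fallback is a covalent resolution.
- It sets out from 6. Esterification with (S)-methoxy(phenyl)acetic acid (N,N'-dicyclohexylcarbodiimide, DMAP, CH2Cl2) should give two diastereomeric esters.
- These are the (S)-O-methylmandelate of the (3S,4S)-alcohol F2 and the (S)-O-methylmandelate of the (3R,4R)-alcohol F3, which are separated by chromatography or crystallisation.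
- Mild methanolysis of F2 (K2CO3, MeOH, 0 °C) comes back to the route at 7.

Step 6. An allylic oxygen substituent may be lost, or the alkene over-reduced, during electron transfer to the fully substituted vinyl sulfone. The fallback replaces electron transfer by a radical substitution.
- It sets out from 8. Bu3SnH and AIBN in toluene at reflux should exchange the sulfonyl group for tin by addition–fragmentation and give the C2 tributylstannyl cyclohexenetriol F4.
- HCl in MeOH should then protonate the C–Sn bond in place and remove the silyl ether at the same time. The route is rejoined at 10 and step 7 is skipped.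

Step 3. The dienol may aromatise, or the bridge may open incompletely, when addition and elimination run in one flask. The fallback separates the two events.
- It sets out from 4. Catalytic NaOMe in MeOH at 0 °C should give, after exo protonation, the saturated rac-3-exo-methoxy-2-endo-(p-tolylsulfonyl)-7-oxanorbornene F1, which is isolated.
- LiN(SiMe3)2 in THF at −78 °C then deprotonates C2 and triggers the β-elimination of the bridge under kinetic, aprotic conditions. A cold AcOH quench comes back to the route at 6.

**Further compounds**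

F1 | step 3 | rac-3-exo-methoxy-2-endo-(p-tolylsulfonyl)-1-[(tert-butyldimethylsilyloxy)methyl]-7-oxabicyclo[2.2.1]hept-5-ene | CO[C@@H]1[C@@H](S(=O)(=O)c2ccc(C)cc2)[C@@]2(CO[Si](C)(C)C(C)(C)C)C=C[C@@H]1O2.CO[C@H]1[C@H](S(=O)(=O)c2ccc(C)cc2)[C@]2(CO[Si](C)(C)C(C)(C)C)C=C[C@H]1O2
F2 | step 4 | (S)-O-methylmandelate of the (3S,4S)-alcohol | CO[C@@H]1C(S(=O)(=O)c2ccc(C)cc2)=C(CO[Si](C)(C)C(C)(C)C)C=C[C@@H]1OC(=O)[C@@H](OC)c1ccccc1
F3 | step 4 | (S)-O-methylmandelate of the (3R,4R)-alcohol | CO[C@H]1C(S(=O)(=O)c2ccc(C)cc2)=C(CO[Si](C)(C)C(C)(C)C)C=C[C@H]1OC(=O)[C@@H](OC)c1ccccc1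
F4 | step 6 | C2 tributylstannyl cyclohexenetriol | CO[C@@H]1C([Sn](CCCC)(CCCC)CCCC)=C(CO[Si](C)(C)C(C)(C)C)[C@@H](O)[C@@H](O)[C@@H]1O
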